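**Plan**

- Retrosynthesis: the O5 and O7 benzoates are removed and O4 is regarded as silylated. Both allylic C–O bonds, C3–O and C6–O, are then cut back to one molecule of O2 and a cyclohexa-1,3-diene.
- Enabling feature: in the cyclohexene ring (C1 bearing C7H2O, C2 the vinylic CH, C3 to C6 the carbinol carbons) the C3 and C6 hydroxyls lie cis-1,4 across C1=C2. The ring is therefore a reduced 2,3-dioxabicyclo[2.2.2]oct-5-ene, the [4+2] adduct of singlet oxygen and the diene C6=C1–C2=C3.
- Forward order: the carbocycle comes from (−)-shikimic acid. O3 is expelled by a palladium-mediated 1,4-elimination (C3–O with a C6 hydrogen) to give the diene. The 1,2-dioxane ring closes in the photooxygenation and is opened again by O–O reduction after dibenzoylation; desilylation ends the route.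
- Stereochemistry: C4 and C5 are those of shikimic acid and are never touched. C3 and C6 arise together in the cycloaddition, on the face of the free C5 hydroxyl and opposite the C4 silyl ether.

Key step: step 8

Remark: shikimic acid numbering is kept throughout (C1 bears C7, C2 is the vinylic CH, then C3 to C6 round the ring); "upper face" means the face of the C5 oxygen.

**Step 1**
Reactants: 1 (−)-shikimic acid
Product: 3 methyl 3,4-O-isopropylideneshikimate, via methyl shikimate 2 (not isolated)
Conditions: MeOH, CSA (cat.), reflux; evaporate; then Me2C(OMe)2, acetone, rt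
Reagents that add atoms: methanol, CO; 2,2-dimethoxypropane, COC(C)(C)OC
Why: Fischer esterification followed by acid-catalysed transacetalisation, in which only the cis-3,4-diol closes an unstrained five-membered dioxolane, should leave the C5 hydroxyl as the single free alcohol with no stereocentre touched.

**Step 2**
Reactants: 3 methyl 3,4-O-isopropylideneshikimate
Product: 4 methyl 3,4-O-isopropylidene-5-O-pivaloylshikimate
Conditions: PivCl, pyridine, DMAP (cat.), CH2Cl2, 0 °C to rt
Reagents that add atoms: pivaloyl chloride, CC(C)(C)C(=O)Cl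
Why: DMAP-catalysed acylation of the only free hydroxyl installs a pivalate, chosen because it survives aqueous acid, migrates and ionises reluctantly, and falls to i-Bu2AlH in step 7 in the same operation that reduces the ester.

**Step 3**
Reactants: 4 methyl 3,4-O-isopropylidene-5-O-pivaloylshikimate
Product: 5 methyl 5-O-pivaloylshikimate
Conditions: AcOH/H2O (4:1), 50 °C
Reagents that add atoms: none
Why: Acid-catalysed acetal hydrolysis should free the cis-3,4-diol while the methyl ester and the hindered pivalate are inert to warm aqueous acetic acid.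

**Step 4**
Reactants: 5 methyl 5-O-pivaloylshikimate
Product: 6 methyl 3,4-O-carbonyl-5-O-pivaloylshikimate
Conditions: CDI, CH2Cl2, rt
Reagents that add atoms: N,N'-carbonyldiimidazole, O=C(n1ccnc1)n1ccnc1
Why: Double acyl transfer from the carbonyl-diimidazole reagent to a cis-vicinal diol closes the five-membered cyclic carbonate, which turns the allylic C3 oxygen into a strained leaving group.

**Step 5**
Reactants: 6 methyl 3,4-O-carbonyl-5-O-pivaloylshikimate
Product: 7 methyl (4R,5R)-4-hydroxy-5-pivaloyloxycyclohexa-1(6),2-diene-1-carboxylate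
Conditions: Pd(PPh3)4 (5 mol %), THF, 45 °C
Reagents that add atoms: none
Why: In this decarboxylative Tsuji–Trost 1,4-elimination, zerovalent palladium ionises the allylic C3–O bond from the face opposite the carbonate, CO2 leaves, and loss of a C6 hydrogen from the π-allyl complex (C1–C2–C3) should give the cross-conjugated dienoate with the C4 oxygen set free as the alcohol and C4 and C5 untouched.

**Step 6**
Reactants: 7 methyl (4R,5R)-4-hydroxy-5-pivaloyloxycyclohexa-1(6),2-diene-1-carboxylate
Product: 8 methyl (4R,5R)-5-pivaloyloxy-4-(triisopropylsilyloxy)cyclohexa-1(6),2-diene-1-carboxylate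
Conditions: TIPSOTf, 2,6-lutidine, CH2Cl2, −78 to 0 °C
Reagents that add atoms: triisopropylsilyl triflate, CC(C)[Si](OS(=O)(=O)C(F)(F)F)(C(C)C)C(C)C
Why: Silyl triflate with a hindered pyridine base silylates the secondary allylic alcohol without free acid or strong base, so the diene should not aromatise and the pivalate should not migrate.

**Step 7**
Reactants: 8 methyl (4R,5R)-5-pivaloyloxy-4-(triisopropylsilyloxy)cyclohexa-1(6),2-diene-1-carboxylate
Product: 9 (4R,5R)-1-(hydroxymethyl)-4-(triisopropylsilyloxy)cyclohexa-1(6),2-dien-5-ol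
Conditions: i-Bu2AlH (6 equiv), CH2Cl2, −78 to −20 °C; aq. potassium sodium tartrate
Reagents that add atoms: none
Why: Hydride reduction with i-Bu2AlH takes the conjugated methyl ester in 1,2-fashion to the primary allylic alcohol and cleaves the pivalate in the same flask, which frees the C5 hydroxyl and makes the diene electron-rich, while the silyl ether and the diene are inert at low temperature.

**Step 8**
Reactants: 9 (4R,5R)-1-(hydroxymethyl)-4-(triisopropylsilyloxy)cyclohexa-1(6),2-dien-5-ol
Product: 10 (3S,4S,5R,6R)-3,6-epidioxy-1-(hydroxymethyl)-4-(triisopropylsilyloxy)cyclohex-1-en-5-ol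
Conditions: O2 (1 atm), tetraphenylporphyrin (cat.), CH2Cl2, −30 °C, visible light (white LEDs)
Reagents that add atoms: dioxygen, O=O
Why: Sensitised singlet oxygen adds to the s-cis-locked diene C6=C1–C2=C3 in a concerted, suprafacial [4+2] cycloaddition, the reaction by which cyclohexa-1,3-dienes give 2,3-dioxabicyclo[2.2.2]oct-5-enes. The new six-membered 1,2-dioxane ring (O–C3–C2=C1–C6–O) closes by simultaneous formation of the C3–O and C6–O bonds on one face, which moves the alkene to C1=C2. Both new stereocentres, C3 (S) and C6 (R), follow from the face of attack alone, because suprafacial addition forces the two oxygens cis. The step needs π-facial selectivity, and two substrate elements should secure it: the free allylic C5 hydroxyl hydrogen-bonds the incoming electrophilic oxygen on its own face in a non-coordinating solvent, and the bulky silyl ether on C4 covers the opposite face at the C3 terminus. Preference for cycloaddition over the ene reaction rests on the fixed cisoid geometry and on the ester-free, electron-rich diene made in step 7. Low temperature and direct use of the product should guard against aromatisation of the diene and thermal rearrangement of the peroxide.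

**Step 9**
Reactants: 10 (3S,4S,5R,6R)-3,6-epidioxy-1-(hydroxymethyl)-4-(triisopropylsilyloxy)cyclohex-1-en-5-ol; 11 benzoyl chloride
Product: 12 (3S,4S,5R,6R)-5-benzoyloxy-1-(benzoyloxymethyl)-3,6-epidioxy-4-(triisopropylsilyloxy)cyclohex-1-ene
Conditions: BzCl (3 equiv), pyridine, CH2Cl2, 0 °C
Reagents that add atoms: benzoyl chloride (11), O=C(Cl)c1ccccc1
Why: Acylation of the primary C7 and secondary C5 hydroxyls in pyridine, a base too weak to deprotonate the peroxide bridgeheads (no Kornblum–DeLaMare opening), should place both benzoates while O3 and O6 are still locked in the peroxide.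

**Step 10**
Reactants: 12 (3S,4S,5R,6R)-5-benzoyloxy-1-(benzoyloxymethyl)-3,6-epidioxy-4-(triisopropylsilyloxy)cyclohex-1-ene
Product: 13 [(3S,4R,5R,6R)-5-benzoyloxy-3,6-dihydroxy-4-(triisopropylsilyloxy)cyclohex-1-en-1-yl]methyl benzoate
Conditions: thiourea, MeOH, rt
Reagents that add atoms: none
Why: Thiourea reduction cleaves only the O–O bond of the bicyclic peroxide, so both C–O bonds stay intact and the cis-C3,C6-diol should appear with the configuration fixed in step 8, the benzoates, silyl ether and alkene being untouched.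

**Step 11**
Reactants: 13 [(3S,4R,5R,6R)-5-benzoyloxy-3,6-dihydroxy-4-(triisopropylsilyloxy)cyclohex-1-en-1-yl]methyl benzoate
Product: 14 [(3S,4R,5R,6R)-5-benzoyloxy-3,4,6-trihydroxycyclohex-1-en-1-yl]methyl benzoate
Conditions: HF·pyridine, pyridine, THF, 0 °C to rt
Reagents that add atoms: none
Why: Fluoride-mediated Si–O cleavage under mildly acidic, pyridine-buffered conditions should remove the silyl ether without the basic medium that would let the C5 benzoate move to its neighbours O4 or O6.

**Compound list**

1 | (−)-shikimic acid, (3R,4S,5R)-3,4,5-trihydroxycyclohex-1-ene-1-carboxylic acid | OC(=O)C1=C[C@@H](O)[C@@H](O)[C@H](O)C1 | starting material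
2 | methyl shikimate, methyl (3R,4S,5R)-3,4,5-trihydroxycyclohex-1-ene-1-carboxylate | COC(=O)C1=C[C@@H](O)[C@@H](O)[C@H](O)C1 | intermediate
3 | methyl 3,4-O-isopropylideneshikimate (cis-fused dioxolane on O3/O4, free 5-OH; 3R,4S,5R) | COC(=O)C1=C[C@H]2OC(C)(C)O[C@H]2[C@H](O)C1 | intermediate
4 | methyl 3,4-O-isopropylidene-5-O-pivaloylshikimate (shikimic acid configuration) | COC(=O)C1=C[C@H]2OC(C)(C)O[C@H]2[C@H](OC(=O)C(C)(C)C)C1 | intermediate
5 | methyl 5-O-pivaloylshikimate (free cis-3,4-diol; shikimic acid configuration at C3, C4, C5) | COC(=O)C1=C[C@@H](O)[C@@H](O)[C@H](OC(=O)C(C)(C)C)C1 | intermediate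
6 | methyl 3,4-O-carbonyl-5-O-pivaloylshikimate (cis-fused cyclic carbonate; shikimic acid configuration) | COC(=O)C1=C[C@H]2OC(=O)O[C@H]2[C@H](OC(=O)C(C)(C)C)C1 | intermediate
7 | methyl (4R,5R)-4-hydroxy-5-pivaloyloxycyclohexa-1(6),2-diene-1-carboxylate (trans; diene C6=C1–C2=C3) | COC(=O)C1=C[C@@H](OC(=O)C(C)(C)C)[C@H](O)C=C1 | intermediate
8 | methyl (4R,5R)-5-pivaloyloxy-4-(triisopropylsilyloxy)cyclohexa-1(6),2-diene-1-carboxylate | COC(=O)C1=C[C@@H](OC(=O)C(C)(C)C)[C@H](O[Si](C(C)C)(C(C)C)C(C)C)C=C1 | intermediate
9 | (4R,5R)-1-(hydroxymethyl)-4-(triisopropylsilyloxy)cyclohexa-1(6),2-dien-5-ol (diene diol, trans) | OCC1=C[C@@H](O)[C@H](O[Si](C(C)C)(C(C)C)C(C)C)C=C1 | intermediate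
10 | (3S,4S,5R,6R)-3,6-epidioxy-1-(hydroxymethyl)-4-(triisopropylsilyloxy)cyclohex-1-en-5-ol (2,3-dioxabicyclo[2.2.2]oct-5-ene; peroxide bridge cis to 5-OH, trans to 4-OSi) | OCC1=C[C@H](OO2)[C@@H](O[Si](C(C)C)(C(C)C)C(C)C)[C@H](O)[C@@H]12 | intermediate
11 | benzoyl chloride | O=C(Cl)c1ccccc1 | starting material
12 | (3S,4S,5R,6R)-5-benzoyloxy-1-(benzoyloxymethyl)-3,6-epidioxy-4-(triisopropylsilyloxy)cyclohex-1-ene | O=C(OCC1=C[C@H](OO2)[C@@H](O[Si](C(C)C)(C(C)C)C(C)C)[C@H](OC(=O)c3ccccc3)[C@@H]12)c1ccccc1 | intermediate
13 | [(3S,4R,5R,6R)-5-benzoyloxy-3,6-dihydroxy-4-(triisopropylsilyloxy)cyclohex-1-en-1-yl]methyl benzoate | O=C(OCC1=C[C@H](O)[C@@H](O[Si](C(C)C)(C(C)C)C(C)C)[C@H](OC(=O)c2ccccc2)[C@@H]1O)c1ccccc1 | intermediate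
14 | [(3S,4R,5R,6R)-5-benzoyloxy-3,4,6-trihydroxycyclohex-1-en-1-yl]methyl benzoate (CNP0198957.7) | O=C(OCC1=C[C@H](O)[C@@H](O)[C@H](OC(=O)c2ccccc2)[C@@H]1O)c1ccccc1 | target

**Step count and risks**

Total step count: 11 (step 1 is a two-stage operation in one flask).
Longest linear sequence: 11 steps from shikimic acid; the route is fully linear, benzoyl chloride entering in step 9.

Steps most likely to fail:

1. Step 5. After ionisation the C4 alkoxide may hand its own carbinol hydrogen to palladium (hydride shift to a C4 ketone instead of loss of the C6 hydrogen). The pivaloyl group may also migrate to that alkoxide, or a second ionisation at the now allylic C5 ester may aromatise the ring. The fallback sets out from 5 and rejoins the route at 8, and it avoids a ring alkoxide altogether. Selective acylation of the allylic O3 (ClCO2Me, pyridine, CH2Cl2, −40 °C; O4 is flanked by the pivalate) should give methyl 3-O-methoxycarbonyl-5-O-pivaloylshikimate F1. Silylation of O4 (TIPSOTf, 2,6-lutidine, CH2Cl2) then gives methyl 3-O-methoxycarbonyl-5-O-pivaloyl-4-O-(triisopropylsilyl)shikimate F2. A neutral Tsuji–Trost elimination of this acyclic allylic carbonate (Pd(PPh3)4, THF, 60 °C), with the expelled methoxide as the base, should deliver 8 directly.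

2. Step 8. Facial discrimination may be poor if the C5 hydroxyl is tied up in hydrogen bonding to O7 rather than to the incoming oxygen. Ene hydroperoxidation may compete, or the diene may aromatise before it reacts. The fallback sets out from 9 and rejoins the route at 13, and it forms the two C–O bonds one after the other.
   - Hydroxyl-directed vanadium-catalysed epoxidation (VO(acac)2, t-BuOOH, CH2Cl2, 0 °C) of the C6=C1 alkene, which is allylic to both free hydroxyls, should give on the face of the ring hydroxyl 1,6-epoxy-1-(hydroxymethyl)-4-(triisopropylsilyloxy)cyclohex-2-en-5-ol F3.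
   - Benzoylation (BzCl, pyridine) gives 5-benzoyloxy-1-(benzoyloxymethyl)-1,6-epoxy-4-(triisopropylsilyloxy)cyclohex-2-ene F4.
   - Opening of the vinyl epoxide with acetic acid under zerovalent palladium catalysis (Pd(PPh3)4, AcOH, THF, 0 °C) proceeds by ionisation at C1 from the face opposite the epoxide and carboxylate attack at C3 from the face opposite the metal. It should give the cis-1,4 product [(3S,4R,5R,6R)-3-acetoxy-5-benzoyloxy-6-hydroxy-4-(triisopropylsilyloxy)cyclohex-1-en-1-yl]methyl benzoate F5.
   - Acid-catalysed methanolysis of the acetate (HCl (cat.), MeOH, 0 °C to rt), which spares the benzoates and the silyl ether, gives 13.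

3. Step 9. Base may open the peroxide at a bridgehead C–H (Kornblum–DeLaMare path), or the hindered C5 hydroxyl may acylate so slowly that forcing conditions destroy the bicycle. The fallback sets out from 9 and rejoins the route at 12, and it acylates before the peroxide exists. Benzoylation of the diene diol (BzCl, pyridine, CH2Cl2, 0 °C) should give (4R,5R)-5-benzoyloxy-1-(benzoyloxymethyl)-4-(triisopropylsilyloxy)cyclohexa-1(6),2-diene F6. Photooxygenation of this diene under the conditions of step 8 then gives 12. Face selection in that case rests on steric shielding of the lower face by the C4 silyl ether alone, without hydrogen-bond steering.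

**Further compounds**

F1 | step 5 | methyl 3-O-methoxycarbonyl-5-O-pivaloylshikimate | COC(=O)C1=C[C@@H](OC(=O)OC)[C@@H](O)[C@H](OC(=O)C(C)(C)C)C1
F2 | step 5 | methyl 3-O-methoxycarbonyl-5-O-pivaloyl-4-O-(triisopropylsilyl)shikimate | COC(=O)C1=C[C@@H](OC(=O)OC)[C@@H](O[Si](C(C)C)(C(C)C)C(C)C)[C@H](OC(=O)C(C)(C)C)C1
F3 | step 8 | 1,6-epoxy-1-(hydroxymethyl)-4-(triisopropylsilyloxy)cyclohex-2-en-5-ol (epoxide oxygen cis to 5-OH) | OC[C@@]1(O2)C=C[C@@H](O[Si](C(C)C)(C(C)C)C(C)C)[C@H](O)[C@@H]12
F4 | step 8 | 5-benzoyloxy-1-(benzoyloxymethyl)-1,6-epoxy-4-(triisopropylsilyloxy)cyclohex-2-ene (epoxide oxygen cis to 5-OBz) | O=C(OC[C@@]1(O2)C=C[C@@H](O[Si](C(C)C)(C(C)C)C(C)C)[C@H](OC(=O)c3ccccc3)[C@@H]12)c1ccccc1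
F5 | step 8 | [(3S,4R,5R,6R)-3-acetoxy-5-benzoyloxy-6-hydroxy-4-(triisopropylsilyloxy)cyclohex-1-en-1-yl]methyl benzoate | O=C(OCC1=C[C@H](OC(C)=O)[C@@H](O[Si](C(C)C)(C(C)C)C(C)C)[C@H](OC(=O)c2ccccc2)[C@@H]1O)c1ccccc1
F6 | step 9 | (4R,5R)-5-benzoyloxy-1-(benzoyloxymethyl)-4-(triisopropylsilyloxy)cyclohexa-1(6),2-diene | O=C(OCC1=C[C@@H](OC(=O)c2ccccc2)[C@H](O[Si](C(C)C)(C(C)C)C(C)C)C=C1)c1ccccc1
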